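The route rests on cutting two bonds around the ring B carbon C8 that ends as the exocyclic methylene (labdane numbering): C10–C20 (angular methyl) and C9–C11 (side chain). Since the quaternary C10 is β and the chain-bearing C9 is α to C8, both bonds can be made in one flask from a C8(=O)–C9=C10 octalone. A methyl cuprate adds to C10 and the C8 enolate so formed is captured at C9 by an α-silyl vinyl ketone, giving the cis-fused 8,13-dione with C10 and C9 set. The precursor is an enantiopure ring A/B octalone that already holds the C4 methyl/ester quaternary centre and the C5 hydrogen.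

Key step: step 9

Remark 1 (reading of the target): the SMILES describes a cis-fused decalin with H5, the C10 methyl, the C4 methyl and the C9 chain on one face and the C4 ester on the other, (4R,5S,9S,10R,13R) in labdane numbering.
Remark 2: the 1-phenylethylamine enantiomer used is the one that gives the less soluble salt with the (R)-acid in step 4.
Remark 3: the (S)-ligand in step 12 is assigned by analogy with the usual sense for geraniol and geranic acid ((S)-BINAP giving the (R)-configured β-methyl centre); a model run would confirm it, and the (R)-ligand is used if the sense is opposite.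

Step 1
Reactants: 1 6-methoxy-1-tetralone
Product: 2 6-methoxy-1,2,3,4-tetrahydronaphthalene-1-carbonitrile (racemic)
Conditions: TosMIC, t-BuOK, DME/EtOH, 0 °C → rt
Reagents that add atoms: p-toluenesulfonylmethyl isocyanide (TosMIC), Cc1ccc(cc1)S(=O)(=O)C[N+]#[C-]
Why: Van Leusen reductive cyanation turns the aryl ketone directly into the secondary benzylic nitrile, the tosyl group leaving as sulfinate and the isocyanide carbon as ethyl formate; the new centre needs no control because it is methylated and resolved later.

Step 2
Reactants: 2 6-methoxy-1,2,3,4-tetrahydronaphthalene-1-carbonitrile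
Product: 3 6-methoxy-1-methyl-1,2,3,4-tetrahydronaphthalene-1-carbonitrile (racemic)
Conditions: LiN(i-Pr)2, THF, −78 °C; MeI, −78 → 0 °C
Reagents that add atoms: iodomethane, CI
Why: α-alkylation of the benzylic, nitrile-stabilised carbanion with methyl iodide builds the future C4 quaternary centre (racemic) cleanly, since the small linear nitrile offers little hindrance and only one acidic position exists.

Step 3
Reactants: 3 6-methoxy-1-methyl-1,2,3,4-tetrahydronaphthalene-1-carbonitrile
Product: 4 6-methoxy-1-methyl-1,2,3,4-tetrahydronaphthalene-1-carboxylic acid (racemic)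
Conditions: KOH, HOCH2CH2OH, 190 °C; then aq HCl
Reagents that add atoms: potassium hydroxide, [K+].[OH-]; water, O
Why: forcing alkaline hydrolysis of the hindered tertiary nitrile (through the amide) gives the acid needed for resolution and for the Birch step, which a nitrile would not survive; the quaternary centre cannot epimerise and the aryl methyl ether tolerates hydroxide.

Step 4
Reactants: 4 6-methoxy-1-methyl-1,2,3,4-tetrahydronaphthalene-1-carboxylic acid (racemic)
Product: 5 (1R)-6-methoxy-1-methyl-1,2,3,4-tetrahydronaphthalene-1-carboxylic acid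
Conditions: 1-phenylethylamine (enantiomer giving the (R)-acid), EtOH, salt recrystallised to constant rotation; then 2 M HCl, EtOAc
Reagents that add atoms: none
Why: classical resolution by crystallisation of diastereomeric ammonium salts supplies the (R)-acid, which is the C4 centre of the target (ester α, methyl β), and a quaternary α-aryl acid cannot racemise afterwards.

Step 5
Reactants: 5 (1R)-6-methoxy-1-methyl-1,2,3,4-tetrahydronaphthalene-1-carboxylic acid
Product: 7 (1R,8aS)-1-methyl-6-oxo-1,2,3,4,6,7,8,8a-octahydronaphthalene-1-carboxylic acid, via dihydroanisole acid 6 (not isolated)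
Conditions: Li, NH3(l), THF, t-BuOH, −78 → −33 °C; NH4Cl; then 2 M HCl, THF, 40 °C
Reagents that add atoms: water, O
Why: Birch reduction leaves the carboxylate untouched and gives the 2,5-dihydroanisole 6; aqueous acid then hydrolyses the enol ether and moves the C5=C10 bond into conjugation, so C5 is protonated under thermodynamic control through the dienol, where the epimer with H5 anti to an axial C4 carboxyl and the C4 methyl equatorial should predominate, though only modestly, and the mixture is carried into step 6.

Step 6
Reactants: 7 (1R,8aS)-1-methyl-6-oxo-1,2,3,4,6,7,8,8a-octahydronaphthalene-1-carboxylic acid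
Product: 8 methyl (1R,8aS)-1-methyl-6-oxo-1,2,3,4,6,7,8,8a-octahydronaphthalene-1-carboxylate
Conditions: MeI, K2CO3, DMF, rt; SiO2 separation of the C5 epimers (minor epimer: DBU, PhMe, 80 °C, recycled)
Reagents that add atoms: iodomethane, CI
Why: SN2 O-methylation of the carboxylate is insensitive to the hindrance at C4 and leaves the enone alone; the C5 epimers should be separable as esters and the unwanted (1R,8aR) ester is re-equilibrated with DBU and recycled, so only the (4R,5S) octalone enters the key step.

Step 7
Reactants: 9 (1-bromovinyl)trimethylsilane; 10 acetaldehyde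
Product: 12 3-(trimethylsilyl)but-3-en-2-ol (racemic), via Grignard reagent 11 (not isolated)
Conditions: Mg, THF, reflux; then CH3CHO, 0 °C; aq NH4Cl
Reagents that add atoms: none
Why: Grignard formation from the α-bromovinylsilane and 1,2-addition to acetaldehyde give the α-silyl allylic alcohol; the carbinol centre is oxidised away in step 8, so no stereocontrol is needed.

Step 8
Reactants: 12 3-(trimethylsilyl)but-3-en-2-ol
Product: 13 3-(trimethylsilyl)but-3-en-2-one
Conditions: Dess–Martin periodinane, CH2Cl2, 0 °C → rt; distilled and used at once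
Reagents that add atoms: none
Why: Dess–Martin oxidation of the secondary allylic alcohol under non-aqueous, nearly neutral conditions should give the α-silyl vinyl ketone without protodesilylation of the vinylsilane.

Step 9
Reactants: 8 methyl (1R,8aS)-1-methyl-6-oxo-1,2,3,4,6,7,8,8a-octahydronaphthalene-1-carboxylate; 13 3-(trimethylsilyl)but-3-en-2-one
Product: 16 methyl (1R,4aS,5R,8aS)-1,4a-dimethyl-6-oxo-5-(3-oxobutyl)decahydronaphthalene-1-carboxylate, via lithium enolate 14 (not isolated), via silyl diketone 15 (not isolated)
Conditions: CuI, MeLi (2 equiv), Et2O, 0 °C; 8, −78 → 0 °C; then 13, THF, −78 → −20 °C; aq NH4Cl; then KF, AcOH, MeOH, 0 °C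
Reagents that add atoms: lithium dimethylcuprate, [Li+].C[Cu-]C
Why: The homocuprate π-complexes the C8(=O)–C9=C10 enone, transfers methyl to C10 by oxidative addition and reductive elimination and leaves the C8 enolate 14 with its double bond fixed at C8=C9; this enolate adds through C9 to the terminal carbon of 13, the silyl group stabilising the new α-silyl enolate and suppressing proton transfer and polymerisation, and buffered fluoride then removes silicon from 15 without a base able to start aldol closure. The closest known reaction type is organocuprate conjugate addition to a cyclic enone with in situ Michael trapping of the enolate by an α-silyl vinyl ketone, stopped at the 1,5-diketone. No ring is closed. C10 is set by stereoelectronic control: methyl enters perpendicular to the enone on the face of H5, anti to the pseudoaxial C5–C4 bond, while the opposite face is shielded by the axial C4 ester, so the cis-fused decalin results. C9 is set by approach of 13 to the face cis to the new methyl, because the other face lies under the axial C5–C4 bond; this epimer (chain equatorial) is also expected to be the more stable one, so any minor epimer is corrected by enolisation in step 11. The step needs 1,4- rather than 1,2-addition and C- rather than O-alkylation at one defined enolate terminus, which the soft cuprate, the aprotic medium and the regiodefined C8 enolate secure.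

Step 10
Reactants: 16 methyl (1R,4aS,5R,8aS)-1,4a-dimethyl-6-oxo-5-(3-oxobutyl)decahydronaphthalene-1-carboxylate; 17 trimethyl phosphonoacetate
Product: 18 methyl (1R,4aS,5R,8aS)-5-[(3E)-5-methoxy-3-methyl-5-oxopent-3-en-1-yl]-1,4a-dimethyl-6-oxodecahydronaphthalene-1-carboxylate
Conditions: 17 (1.5 equiv), NaH (1.4 equiv), THF, 0 °C; then 16, 0 °C → rt; SiO2 to remove the (Z)-isomer
Reagents that add atoms: none
Why: Horner–Wadsworth–Emmons olefination should take place at the unhindered C13 methyl ketone and not at the C8 ketone flanked by C9 and the quaternary C10, giving mainly the (E)-enoate; the phosphonate is kept in excess over NaH so that no base stronger than the stabilised carbanion is present, which limits aldol closure of the 1,5-diketone, and the (Z)-isomer is removed because it would give the C13 epimer in step 12.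

Step 11
Reactants: 18 methyl (1R,4aS,5R,8aS)-5-[(3E)-5-methoxy-3-methyl-5-oxopent-3-en-1-yl]-1,4a-dimethyl-6-oxodecahydronaphthalene-1-carboxylate
Product: 19 (2E)-5-[(1R,4aS,5R,8aS)-5-(methoxycarbonyl)-5,8a-dimethyl-2-oxodecahydronaphthalen-1-yl]-3-methylpent-2-enoic acid
Conditions: LiOH, THF/MeOH/H2O, rt; then 1 M HCl to pH 3
Reagents that add atoms: lithium hydroxide, [Li+].[OH-]
Why: saponification cleaves only the unhindered conjugated C15 ester, the axial neopentyl C4 ester being inert to LiOH at room temperature, and the same medium equilibrates C9 through the C8 enolate to the epimer with the chain equatorial and cis to the C10 methyl, now without risk of aldol closure because C13 is no longer a ketone.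

Step 12
Reactants: 19 (2E)-5-[(1R,4aS,5R,8aS)-5-(methoxycarbonyl)-5,8a-dimethyl-2-oxodecahydronaphthalen-1-yl]-3-methylpent-2-enoic acid
Product: 20 (3R)-5-[(1R,4aS,5R,8aS)-5-(methoxycarbonyl)-5,8a-dimethyl-2-oxodecahydronaphthalen-1-yl]-3-methylpentanoic acid
Conditions: Ru(OAc)2[(S)-BINAP] (1 mol%), H2 (100 atm), MeOH, 25 °C
Reagents that add atoms: none
Why: carboxylate-directed asymmetric hydrogenation (Noyori type) of the (E)-β,β-disubstituted acrylic acid binds the substrate to ruthenium through the carboxylate and delivers hydrogen to the olefin face fixed by the (S)-ligand, setting (13R) by catalyst control far from the ring centres, while the hindered C8 ketone and the C4 ester are inert to this halide-free complex.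

Step 13
Reactants: 20 (3R)-5-[(1R,4aS,5R,8aS)-5-(methoxycarbonyl)-5,8a-dimethyl-2-oxodecahydronaphthalen-1-yl]-3-methylpentanoic acid
Product: 21 (3R)-5-[(1S,4aS,5R,8aR)-5-(methoxycarbonyl)-5,8a-dimethyl-2-methylidenedecahydronaphthalen-1-yl]-3-methylpentanoic acid
Conditions: Ph3PCH3Br, t-BuOK (4 equiv each), THF, 0 → 60 °C; then dilute HCl to pH 4
Reagents that add atoms: methyltriphenylphosphonium bromide, C[P+](c1ccccc1)(c1ccccc1)c1ccccc1.[Br-]
Why: Wittig methylenation with excess non-stabilised ylide (the first equivalent of base only forms the carboxylate) converts the hindered C8 ketone into the exocyclic methylene, as is usual for 8-oxo ketones of the labdane type; C9 may enolise but its favoured configuration is the required one, and the C4 ester and C13 are not touched.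

Compound list
1 | 6-methoxy-1-tetralone | COc1ccc2C(=O)CCCc2c1 | starting material
2 | 6-methoxy-1,2,3,4-tetrahydronaphthalene-1-carbonitrile (racemic) | COc1ccc2c(c1)CCCC2C#N | intermediate
3 | 6-methoxy-1-methyl-1,2,3,4-tetrahydronaphthalene-1-carbonitrile (racemic) | COc1ccc2c(c1)CCCC2(C)C#N | intermediate
4 | 6-methoxy-1-methyl-1,2,3,4-tetrahydronaphthalene-1-carboxylic acid (racemic) | COc1ccc2c(c1)CCCC2(C)C(=O)O | intermediate
5 | (1R)-6-methoxy-1-methyl-1,2,3,4-tetrahydronaphthalene-1-carboxylic acid | COc1ccc2c(c1)CCC[C@@]2(C)C(=O)O | intermediate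
6 | (1R)-6-methoxy-1-methyl-1,2,3,4,5,8-hexahydronaphthalene-1-carboxylic acid (lithium salt in the flask, not isolated) | COC1=CCC2=C(C1)CCC[C@@]2(C)C(=O)O | intermediate
7 | (1R,8aS)-1-methyl-6-oxo-1,2,3,4,6,7,8,8a-octahydronaphthalene-1-carboxylic acid | O=C1CC[C@H]2C(=C1)CCC[C@@]2(C)C(=O)O | intermediate
8 | methyl (1R,8aS)-1-methyl-6-oxo-1,2,3,4,6,7,8,8a-octahydronaphthalene-1-carboxylate (key-step precursor; H5 cis to the C4 methyl) | O=C1CC[C@H]2C(=C1)CCC[C@@]2(C)C(=O)OC | intermediate
9 | (1-bromovinyl)trimethylsilane | C=C(Br)[Si](C)(C)C | starting material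
10 | acetaldehyde | CC=O | starting material
11 | [1-(trimethylsilyl)ethenyl]magnesium bromide (not isolated) | C=C([Mg]Br)[Si](C)(C)C | intermediate
12 | 3-(trimethylsilyl)but-3-en-2-ol (racemic) | CC(O)C(=C)[Si](C)(C)C | intermediate
13 | 3-(trimethylsilyl)but-3-en-2-one | CC(=O)C(=C)[Si](C)(C)C | intermediate
14 | lithium (4aS,5R,8aS)-5-(methoxycarbonyl)-5,8a-dimethyl-3,4,4a,5,6,7,8,8a-octahydronaphthalen-2-olate (C8 enolate, not isolated) | [Li+].[O-]C=1CC[C@H]2[C@](C)(CCC[C@@]2(C)C(=O)OC)C=1 | intermediate
15 | methyl (1R,4aS,5R,8aS)-1,4a-dimethyl-6-oxo-5-[3-oxo-2-(trimethylsilyl)butyl]decahydronaphthalene-1-carboxylate (epimers at the silyl carbon, not isolated) | O=C1CC[C@H]2[C@](C)(CCC[C@@]2(C)C(=O)OC)[C@H]1CC(C(C)=O)[Si](C)(C)C | intermediate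
16 | methyl (1R,4aS,5R,8aS)-1,4a-dimethyl-6-oxo-5-(3-oxobutyl)decahydronaphthalene-1-carboxylate (key-step product, cis-fused) | O=C1CC[C@H]2[C@](C)(CCC[C@@]2(C)C(=O)OC)[C@H]1CCC(C)=O | intermediate
17 | trimethyl phosphonoacetate | COC(=O)CP(=O)(OC)OC | starting material
18 | methyl (1R,4aS,5R,8aS)-5-[(3E)-5-methoxy-3-methyl-5-oxopent-3-en-1-yl]-1,4a-dimethyl-6-oxodecahydronaphthalene-1-carboxylate | O=C1CC[C@H]2[C@](C)(CCC[C@@]2(C)C(=O)OC)[C@H]1CC/C(C)=C/C(=O)OC | intermediate
19 | (2E)-5-[(1R,4aS,5R,8aS)-5-(methoxycarbonyl)-5,8a-dimethyl-2-oxodecahydronaphthalen-1-yl]-3-methylpent-2-enoic acid | O=C1CC[C@H]2[C@](C)(CCC[C@@]2(C)C(=O)OC)[C@H]1CC/C(C)=C/C(=O)O | intermediate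
20 | (3R)-5-[(1R,4aS,5R,8aS)-5-(methoxycarbonyl)-5,8a-dimethyl-2-oxodecahydronaphthalen-1-yl]-3-methylpentanoic acid | O=C1CC[C@H]2[C@](C)(CCC[C@@]2(C)C(=O)OC)[C@H]1CC[C@@H](C)CC(=O)O | intermediate
21 | (3R)-5-[(1S,4aS,5R,8aR)-5-(methoxycarbonyl)-5,8a-dimethyl-2-methylidenedecahydronaphthalen-1-yl]-3-methylpentanoic acid | C=C1CC[C@H]2[C@](C)(CCC[C@@]2(C)C(=O)OC)[C@H]1CC[C@@H](C)CC(=O)O | target

Total step count: 13 (11 on the main line, 2 for the silyl enone 13).
Longest linear sequence: 11 steps (steps 1–6 and 9–13).

Steps most likely to fail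

Step 9. Methyl transfer to the hindered C10 may be slow. The congested C9 enolate may also deprotonate or oligomerise 13 instead of adding to it. The fallback separates the two events; it sets out from 8 and returns at 16. Me2CuLi with Me3SiCl (THF, −78 °C) should give the C8 silyl enol ether, methyl (1R,4aS,8aS)-1,4a-dimethyl-6-[(trimethylsilyl)oxy]-1,2,3,4,4a,7,8,8a-octahydronaphthalene-1-carboxylate F1, with the same facial course of methyl delivery. F1 is isolated and combined with but-3-en-2-one under TiCl4/Ti(Oi-Pr)4 in CH2Cl2 at −78 °C (Mukaiyama–Michael addition). Aqueous work-up gives dione 16.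

Step 10. The carbanion or traces of stronger base may enolise the 1,5-diketone, which then closes by intramolecular aldol condensation faster than the methyl ketone is olefinated. Poor E/Z control would add to the loss. The fallback avoids an equilibrating base; it sets out from 16 and returns at 19. Lithium ethoxyacetylide (ethoxyethyne, n-BuLi, THF, −78 °C) should add to the unhindered C13 ketone to give methyl (1R,4aS,5R,8aS)-5-(5-ethoxy-3-hydroxy-3-methylpent-4-yn-1-yl)-1,4a-dimethyl-6-oxodecahydronaphthalene-1-carboxylate F2. Dilute H2SO4 in EtOH/THF then brings about Meyer–Schuster rearrangement (Arens–van Dorp sequence) to methyl (1R,4aS,5R,8aS)-5-[(3E)-5-ethoxy-3-methyl-5-oxopent-3-en-1-yl]-1,4a-dimethyl-6-oxodecahydronaphthalene-1-carboxylate F3, whose geometric isomers are separated on SiO2. LiOH as in step 11 cleaves the ethyl ester and gives acid 19.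

Step 12. Enantioface discrimination at the β,β-dialkyl acrylic acid may be incomplete, which would leave C13 epimers that are hard to separate. The fallback moves to the allylic alcohol, the substrate class for which this catalyst is most selective; it sets out from 18 and returns at 20. i-Bu2AlH (CH2Cl2, −78 °C) should reduce the conjugated ester and the C8 ketone but not the hindered C4 ester, giving (as both C8 carbinol epimers) methyl (1R,4aS,5R,8aS)-6-hydroxy-5-[(3E)-5-hydroxy-3-methylpent-3-en-1-yl]-1,4a-dimethyldecahydronaphthalene-1-carboxylate F4. Ru(OAc)2[(S)-BINAP] and H2 in MeOH then set C13 as in the geraniol to citronellol case and give methyl (1R,4aS,5R,8aS)-6-hydroxy-5-[(3R)-5-hydroxy-3-methylpentyl]-1,4a-dimethyldecahydronaphthalene-1-carboxylate F5. CrO3/H2SO4 in acetone (Jones oxidation) converts the primary alcohol into the acid and the C8 carbinol into the ketone, which is keto acid 20; C9 can still equilibrate under the basic conditions of step 13.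

Further compounds
F1 | step 9 | methyl (1R,4aS,8aS)-1,4a-dimethyl-6-[(trimethylsilyl)oxy]-1,2,3,4,4a,7,8,8a-octahydronaphthalene-1-carboxylate | C[Si](C)(C)OC=1CC[C@H]2[C@](C)(CCC[C@@]2(C)C(=O)OC)C=1
F2 | step 10 | methyl (1R,4aS,5R,8aS)-5-(5-ethoxy-3-hydroxy-3-methylpent-4-yn-1-yl)-1,4a-dimethyl-6-oxodecahydronaphthalene-1-carboxylate | O=C1CC[C@H]2[C@](C)(CCC[C@@]2(C)C(=O)OC)[C@H]1CCC(C)(O)C#COCC
F3 | step 10 | methyl (1R,4aS,5R,8aS)-5-[(3E)-5-ethoxy-3-methyl-5-oxopent-3-en-1-yl]-1,4a-dimethyl-6-oxodecahydronaphthalene-1-carboxylate | O=C1CC[C@H]2[C@](C)(CCC[C@@]2(C)C(=O)OC)[C@H]1CC/C(C)=C/C(=O)OCC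
F4 | step 12 | methyl (1R,4aS,5R,8aS)-6-hydroxy-5-[(3E)-5-hydroxy-3-methylpent-3-en-1-yl]-1,4a-dimethyldecahydronaphthalene-1-carboxylate | OC1CC[C@H]2[C@](C)(CCC[C@@]2(C)C(=O)OC)[C@H]1CC/C(C)=C/CO
F5 | step 12 | methyl (1R,4aS,5R,8aS)-6-hydroxy-5-[(3R)-5-hydroxy-3-methylpentyl]-1,4a-dimethyldecahydronaphthalene-1-carboxylate | OC1CC[C@H]2[C@](C)(CCC[C@@]2(C)C(=O)OC)[C@H]1CC[C@@H](C)CCO
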